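**Plan**

1. Retrosynthesis: each vinylic C4–Br goes back to the enol oxygen of a tetronic acid, and each lactone loses its ring oxygen O1 (retro-Baeyer–Villiger). Each butenolide thus becomes a cyclobutane-1,3-dione spiro-fused to the central ring, and the bonds then cut are C2(=O)–C3 and C4–C5(spiro).
2. Feature used: in each butenolide the spiro carbon C5 carries O1–C2(=O) on one side and the enol-level carbon C4 on the other. Without O1, the atoms C5, C2, C3 and C4 form a four-membered ring, the [2+2] adduct of a ketene C5=C2=O (a ring carbon of a cyclobutane-1,2-dicarboxylic acid plus its carboxyl carbon) and an oxygen-substituted alkyne C3≡C4–OSi carrying the side chain.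
3. Forward: the central four-membered ring is present from the start (cyclobutene anhydride → trans half-ester → all-trans dibromide). The first butenolide is built at the free carboxyl (ketene/siloxyalkyne [2+2], hydrolysis, oxygen insertion, OH → Br), the second in the same way at the other carboxyl (key cycloaddition), then desilylation and acetylation.
4. Stereochemistry: the absolute configuration of the ring comes from alkaloid-mediated opening of the meso anhydride and is passed by epimerisation and anti-bromination to the two CHBr centres. Each spiro centre is erased in the dione and made anew when oxygen is inserted into the carbonyl anti to the neighbouring ring bromine (O trans, C4 cis to that Br).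
5. The (S) and (R) side chains come from lipase-catalysed kinetic resolution of rac-hex-1-yn-3-ol, run once for the (S)-acetate and once for the remaining (R)-alcohol.

Key step: step 15

Assumption (chemistry): anhydride 11 is taken as a commercial compound. Quinidine is taken to give the (1R,2S) half-ester 13; if the sense is the opposite, quinine is used and nothing else changes. The lipase is taken to acylate the (S)-alcohol, as the size rule for secondary alcohols predicts (propyl large, ethynyl medium); a reversed sense would only exchange the roles of steps 1 and 2.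

**Route**

Step 1
Reactants: 1 rac-hex-1-yn-3-ol
Product: 2 (S)-hex-1-yn-3-yl acetate
Conditions: vinyl acetate, immobilised lipase B from Candida antarctica, methyl tert-butyl ether, 30 °C, stopped short of half conversion; chromatography
Reagents that add atoms: vinyl acetate, C=COC(C)=O
Why: Lipase-catalysed kinetic resolution (transesterification) of a secondary propargylic alcohol should acylate the (S)-alcohol selectively, and stopping below half conversion should keep the isolated acetate enantiomerically pure.

Step 2
Reactants: 1 rac-hex-1-yn-3-ol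
Product: 3 (R)-hex-1-yn-3-ol
Conditions: vinyl acetate, immobilised lipase B from Candida antarctica, methyl tert-butyl ether, 30 °C, run past half conversion; chromatography (alcohol fraction)
Reagents that add atoms: none
Why: The same lipase-catalysed kinetic resolution, pushed beyond half conversion so that the fast-reacting (S)-alcohol is consumed as its acetate, should leave the slow-reacting (R)-alcohol enantiomerically pure.

Step 3
Reactants: 2 (S)-hex-1-yn-3-yl acetate
Product: 4 (S)-hex-1-yn-3-ol
Conditions: K2CO3 (0.2 equiv), CH3OH, 0 °C → rt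
Reagents that add atoms: none
Why: Base-catalysed transesterification frees the alcohol without touching the stereocenter.

Step 4
Reactants: 4 (S)-hex-1-yn-3-ol
Product: 5 (S)-tert-butyl(hex-1-yn-3-yloxy)diphenylsilane
Conditions: tert-butyl(chloro)diphenylsilane, imidazole, DMF, rt
Reagents that add atoms: tert-butyl(chloro)diphenylsilane, CC(C)(C)[Si](Cl)(c1ccccc1)c1ccccc1
Why: Silyl ether formation; the acid-stable, poorly ionising silyl ether is chosen because an acetate at this carbon would be expelled from the enolic intermediates of steps 11 to 16.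

Step 5
Reactants: 3 (R)-hex-1-yn-3-ol
Product: 6 (R)-tert-butyl(hex-1-yn-3-yloxy)diphenylsilane
Conditions: tert-butyl(chloro)diphenylsilane, imidazole, DMF, rt
Reagents that add atoms: tert-butyl(chloro)diphenylsilane, CC(C)(C)[Si](Cl)(c1ccccc1)c1ccccc1
Why: Silyl ether formation as in step 4, on the other enantiomer.

Step 6
Reactants: 5 (S)-tert-butyl(hex-1-yn-3-yloxy)diphenylsilane
Product: 8 (S)-tert-butyldiphenyl({1-[(triisopropylsilyl)oxy]hex-1-yn-3-yl}oxy)silane, via lithium ynolate 7 (not isolated)
Conditions: n-C4H9Li, THF, −78 °C; LiOOC(CH3)3 [from (CH3)3COOH and LiN(SiMe3)2], −78 → 0 °C; (i-Pr)3SiOSO2CF3, −78 °C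
Reagents that add atoms: tert-butyl hydroperoxide (used as its lithium salt), CC(C)(C)OO; triisopropylsilyl trifluoromethanesulfonate, CC(C)[Si](C(C)C)(C(C)C)OS(=O)(=O)C(F)(F)F
Why: Oxidation of a terminal alkyne to a silyl ynol ether (lithium acetylide, oxygen transfer from the lithium peroxide to give the ynolate, O-silylation with a bulky silyl triflate); the stereocenter is not involved.

Step 7
Reactants: 6 (R)-tert-butyl(hex-1-yn-3-yloxy)diphenylsilane
Product: 10 (R)-tert-butyldiphenyl({1-[(triisopropylsilyl)oxy]hex-1-yn-3-yl}oxy)silane, via lithium ynolate 9 (not isolated)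
Conditions: n-C4H9Li, THF, −78 °C; LiOOC(CH3)3 [from (CH3)3COOH and LiN(SiMe3)2], −78 → 0 °C; (i-Pr)3SiOSO2CF3, −78 °C
Reagents that add atoms: tert-butyl hydroperoxide (used as its lithium salt), CC(C)(C)OO; triisopropylsilyl trifluoromethanesulfonate, CC(C)[Si](C(C)C)(C(C)C)OS(=O)(=O)C(F)(F)F
Why: Same alkyne-to-silyl-ynol-ether oxidation as in step 6, on the other enantiomer.

Step 8
Reactants: 11 cis-cyclobut-3-ene-1,2-dicarboxylic anhydride; 12 2-(trimethylsilyl)ethanol
Product: 13 (1R,2S)-2-{[2-(trimethylsilyl)ethoxy]carbonyl}cyclobut-3-ene-1-carboxylic acid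
Conditions: quinidine (1.1 equiv), toluene, −55 °C
Reagents that add atoms: none
Why: Alkaloid-mediated enantioselective alcoholysis (desymmetrisation) of a meso cyclic anhydride; the alkaloid differentiates the two enantiotopic carbonyl groups, which fixes the absolute configuration and tells the two carboxyl groups apart.

Step 9
Reactants: 13 cis half-ester
Product: 14 (1R,2R)-2-{[2-(trimethylsilyl)ethoxy]carbonyl}cyclobut-3-ene-1-carboxylic acid
Conditions: KOC(CH3)3 (2.2 equiv), (CH3)3COH–THF, 0 °C → rt; then HCl (1 M)
Reagents that add atoms: none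
Why: Thermodynamic epimerisation of the ester-bearing carbon through its enolate (the carboxylate-bearing carbon is not deprotonated) should give the more stable trans half-ester without loss of enantiopurity; low temperature limits migration of the double bond into conjugation.

Step 10
Reactants: 14 trans half-ester
Product: 15 (1R,2R,3R,4R)-3,4-dibromo-2-{[2-(trimethylsilyl)ethoxy]carbonyl}cyclobutane-1-carboxylic acid
Conditions: Br2 (1.05 equiv), CH2Cl2, −78 → 0 °C, dark
Reagents that add atoms: bromine, BrBr
Why: Anti addition of bromine through a bromonium ion; bromide should open it at the carbon where it enters trans to the neighbouring carboxyl group, so that each new C–Br bond is trans to both neighbours (all-trans ring), which sets the two CHBr stereocenters of the target.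

Step 11
Reactants: 15 all-trans dibromo acid; 10 (R)-siloxyalkyne
Product: 18 2-(trimethylsilyl)ethyl 6,7-dibromo-2-[(R)-1-(tert-butyldiphenylsilyloxy)butyl]-3-oxo-1-(triisopropylsilyloxy)spiro[3.3]hept-1-ene-5-carboxylate, via acid chloride 16 (not isolated), via ketene 17 (not isolated)
Conditions: (COCl)2, DMF (cat.), CH2Cl2, 0 °C → rt, evaporate; then 10 (1.3 equiv), Et3N (1.2 equiv, syringe pump), toluene, 60 °C
Reagents that add atoms: none
Why: Acid chloride formation, amine-induced dehydrochlorination to the ketene and ketene–siloxyalkyne [2+2] cycloaddition (alkyne β-carbon to the ketene carbonyl carbon, oxygen-bearing carbon to the ring carbon) give the spiro-cyclobutenone; the alkyne should enter anti to the C–Br and ester on the two neighbouring carbons, but this spiro configuration is erased in step 12.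

Step 12
Reactants: 18 spiro-cyclobutenone
Product: 20 2-(trimethylsilyl)ethyl 2,3-dibromo-8-hydroxy-6-oxo-7-[(R)-1-(tert-butyldiphenylsilyloxy)butyl]-5-oxaspiro[3.4]oct-7-ene-1-carboxylate (tetronic acid; lactone O trans to the adjacent ring bromine), via dione 19 (not isolated)
Conditions: HCl (1 M), THF, 0 °C; then H2O2 (35% aq), CF3CH2OH, 0 °C → rt
Reagents that add atoms: hydrogen peroxide, OO
Why: Acid cleaves the silyl enol ether to the spiro cyclobutane-1,3-dione, whose spiro carbon is no longer a fixed stereocenter, and strain-driven Baeyer–Villiger oxidation with non-electrophilic hydrogen peroxide (migration of the quaternary spiro carbon with retention) should insert oxygen into the more accessible carbonyl, the one on the face opposite to the neighbouring C–Br and ester, which sets the spiro centre.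

Step 13
Reactants: 20 tetronic acid
Product: 21 2-(trimethylsilyl)ethyl 2,3,8-tribromo-6-oxo-7-[(R)-1-(tert-butyldiphenylsilyloxy)butyl]-5-oxaspiro[3.4]oct-7-ene-1-carboxylate
Conditions: (COBr)2 (1.5 equiv), DMF (cat.), CH2Cl2, 0 °C → rt
Reagents that add atoms: oxalyl bromide, O=C(Br)C(Br)=O
Why: The tetronic acid is a vinylogous carboxylic acid and the bromoiminium (Vilsmeier-type) reagent converts it into the vinylogous acid bromide by addition–elimination at C4; no stereocenter is affected.

Step 14
Reactants: 21 bromobutenolide ester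
Product: 22 2,3,8-tribromo-6-oxo-7-[(R)-1-(tert-butyldiphenylsilyloxy)butyl]-5-oxaspiro[3.4]oct-7-ene-1-carboxylic acid
Conditions: CF3CO2H–CH2Cl2 (1:1), 0 °C → rt
Reagents that add atoms: none
Why: Acidolysis of the 2-(trimethylsilyl)ethyl ester (β-silyl fragmentation to ethene) frees the second carboxyl group under conditions that the bromides, the lactone and the silyl ether should tolerate.

Step 15
Reactants: 22 bromobutenolide acid; 8 (S)-siloxyalkyne
Product: 25 dispiro cycloadduct (4-bromobutenolide / trans-dibromocyclobutane / 3-(triisopropylsilyloxy)cyclobut-2-enone carrying the (S)-1-(tert-butyldiphenylsilyloxy)butyl group on its C2), via acid chloride 23 (not isolated), via ketene 24 (not isolated)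
Conditions: (COCl)2, DMF (cat.), CH2Cl2, 0 °C, evaporate; then 8 (1.5 equiv), i-Pr2NEt (1.1 equiv, syringe pump), toluene, 60–80 °C
Reagents that add atoms: none
Why: Amine-induced loss of HCl from the acid chloride gives ketene 24, whose terminus is the ring carbon that becomes the spiro centre and whose carbonyl carbon becomes the lactone carbonyl; the nucleophilic β-carbon of the siloxyalkyne (the carbon that carries the side chain) attacks this carbonyl carbon in the ketene plane, and the enolate carbon so formed closes onto the oxygen-stabilised cationic alkyne carbon. The closest known reaction type is the [2+2] cycloaddition of ketenes with silyloxy- or alkoxyalkynes to 3-oxygenated cyclobutenones. The one ring closed is the four-membered cyclobutenone, by an asynchronous [2+2] cycloaddition (C-acylation of the ynol ether first, then collapse of the zwitterion). The new spiro stereocenter is under substrate control: the upper face of the ketene terminus is screened by the vinylic bromine of the neighbouring spirobutenolide, so the alkyne carbon should enter from the lower face, syn to the ring C–Br; this centre is in any case erased in step 16, where both epimers give the same dione, and the (S) carbinol centre of 8 is not touched. The step needs regioselectivity (oxygen-bearing carbon to the ring carbon), which the polarisation of the ynol ether secures, and it needs ketene formation to win over loss of HBr or of the lactone carboxylate, which is favoured because both β-leaving groups are syn to the α-hydrogen in the all-trans ring, so no anti-periplanar elimination is available.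

Step 16
Reactants: 25 dispiro cycloadduct
Product: 27 bis-spiro 4-bromobutenolide tetronic acid (new lactone O trans to the adjacent ring bromine), via dione 26 (not isolated)
Conditions: HCl (1 M), THF, 0 °C; then H2O2 (35% aq), CF3CH2OH, 0 °C → rt
Reagents that add atoms: hydrogen peroxide, OO
Why: As in step 12, desilylation gives the dione in which the new spiro carbon is no longer a fixed stereocenter, and Baeyer–Villiger insertion should occur at the carbonyl that hydrogen peroxide can reach past a C–H and not past the C–Br, the one anti to the neighbouring ring bromine, so that the lactone oxygen ends up trans and the enol carbon cis to that bromine, as in the target.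

Step 17
Reactants: 27 bromobutenolide tetronic acid
Product: 28 bis(4-bromobutenolide) bis(tert-butyldiphenylsilyl ether)
Conditions: (COBr)2 (1.5 equiv), DMF (cat.), CH2Cl2, 0 °C → rt
Reagents that add atoms: oxalyl bromide, O=C(Br)C(Br)=O
Why: Same conversion of a vinylogous acid into its vinylogous acid bromide as in step 13.

Step 18
Reactants: 28 bis(silyl ether)
Product: 29 bis(4-bromobutenolide) diol
Conditions: HF·pyridine, THF, 0 → 40 °C
Reagents that add atoms: none
Why: Fluoride cleavage of both silyl ethers under acidic, weakly nucleophilic conditions that should spare the base-sensitive 4-bromobutenolides.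

Step 19
Reactants: 29 diol
Product: 30 target CNP0266230.1
Conditions: Ac2O (4 equiv), Sc(OSO2CF3)3 (2 mol%), CH3CN, 0 °C
Reagents that add atoms: acetic anhydride, CC(=O)OC(C)=O
Why: Lewis-acid-catalysed acetylation of both secondary alcohols avoids nucleophilic amines that could add to the bromobutenolides, and no stereocenter is touched.

**Compound list**

1 | rac-hex-1-yn-3-ol | CCCC(O)C#C | starting material
2 | (S)-hex-1-yn-3-yl acetate | CCC[C@H](OC(C)=O)C#C | intermediate
3 | (R)-hex-1-yn-3-ol | CCC[C@@H](O)C#C | intermediate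
4 | (S)-hex-1-yn-3-ol | CCC[C@H](O)C#C | intermediate
5 | (S)-tert-butyl(hex-1-yn-3-yloxy)diphenylsilane | CCC[C@H](O[Si](c1ccccc1)(c1ccccc1)C(C)(C)C)C#C | intermediate
6 | (R)-tert-butyl(hex-1-yn-3-yloxy)diphenylsilane | CCC[C@@H](O[Si](c1ccccc1)(c1ccccc1)C(C)(C)C)C#C | intermediate
7 | lithium (S)-3-(tert-butyldiphenylsilyloxy)hex-1-yn-1-olate | CCC[C@H](O[Si](c1ccccc1)(c1ccccc1)C(C)(C)C)C#C[O-].[Li+] | intermediate
8 | (S)-tert-butyldiphenyl({1-[(triisopropylsilyl)oxy]hex-1-yn-3-yl}oxy)silane | CCC[C@H](O[Si](c1ccccc1)(c1ccccc1)C(C)(C)C)C#CO[Si](C(C)C)(C(C)C)C(C)C | intermediate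
9 | lithium (R)-3-(tert-butyldiphenylsilyloxy)hex-1-yn-1-olate | CCC[C@@H](O[Si](c1ccccc1)(c1ccccc1)C(C)(C)C)C#C[O-].[Li+] | intermediate
10 | (R)-tert-butyldiphenyl({1-[(triisopropylsilyl)oxy]hex-1-yn-3-yl}oxy)silane | CCC[C@@H](O[Si](c1ccccc1)(c1ccccc1)C(C)(C)C)C#CO[Si](C(C)C)(C(C)C)C(C)C | intermediate
11 | cis-cyclobut-3-ene-1,2-dicarboxylic anhydride (meso) | O=C1OC(=O)[C@H]2C=C[C@@H]12 | starting material
12 | 2-(trimethylsilyl)ethanol | C[Si](C)(C)CCO | starting material
13 | (1R,2S)-2-{[2-(trimethylsilyl)ethoxy]carbonyl}cyclobut-3-ene-1-carboxylic acid (cis) | OC(=O)[C@@H]1C=C[C@@H]1C(=O)OCC[Si](C)(C)C | intermediate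
14 | (1R,2R)-2-{[2-(trimethylsilyl)ethoxy]carbonyl}cyclobut-3-ene-1-carboxylic acid (trans) | OC(=O)[C@@H]1C=C[C@H]1C(=O)OCC[Si](C)(C)C | intermediate
15 | (1R,2R,3R,4R)-3,4-dibromo-2-{[2-(trimethylsilyl)ethoxy]carbonyl}cyclobutane-1-carboxylic acid (all-trans) | OC(=O)[C@@H]1[C@@H](Br)[C@H](Br)[C@H]1C(=O)OCC[Si](C)(C)C | intermediate
16 | 2-(trimethylsilyl)ethyl (1R,2R,3R,4R)-2,3-dibromo-4-(chlorocarbonyl)cyclobutane-1-carboxylate | ClC(=O)[C@@H]1[C@@H](Br)[C@H](Br)[C@H]1C(=O)OCC[Si](C)(C)C | intermediate
17 | 2-(trimethylsilyl)ethyl (1R,2R,3R)-2,3-dibromo-4-(oxomethylidene)cyclobutane-1-carboxylate (ketene) | O=C=C1[C@@H](Br)[C@H](Br)[C@H]1C(=O)OCC[Si](C)(C)C | intermediate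
18 | 2-(trimethylsilyl)ethyl 6,7-dibromo-2-[(R)-1-(tert-butyldiphenylsilyloxy)butyl]-3-oxo-1-(triisopropylsilyloxy)spiro[3.3]hept-1-ene-5-carboxylate (expected spiro epimer: enol-ether carbon anti to the adjacent C–Br) | CC(C)[Si](C(C)C)(C(C)C)OC1=C([C@@H](CCC)O[Si](c3ccccc3)(c3ccccc3)C(C)(C)C)C(=O)[C@]12[C@@H](Br)[C@H](Br)[C@H]2C(=O)OCC[Si](C)(C)C | intermediate
19 | 2-(trimethylsilyl)ethyl 6,7-dibromo-2-[(R)-1-(tert-butyldiphenylsilyloxy)butyl]-1,3-dioxospiro[3.3]heptane-5-carboxylate (drawn as the diketone; spiro carbon not fixed) | O=C1C([C@@H](CCC)O[Si](c3ccccc3)(c3ccccc3)C(C)(C)C)C(=O)C12[C@@H](Br)[C@H](Br)[C@H]2C(=O)OCC[Si](C)(C)C | intermediate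
20 | 2-(trimethylsilyl)ethyl 2,3-dibromo-8-hydroxy-6-oxo-7-[(R)-1-(tert-butyldiphenylsilyloxy)butyl]-5-oxaspiro[3.4]oct-7-ene-1-carboxylate (lactone O trans to adjacent C–Br) | OC1=C([C@@H](CCC)O[Si](c3ccccc3)(c3ccccc3)C(C)(C)C)C(=O)O[C@@]12[C@@H](Br)[C@H](Br)[C@H]2C(=O)OCC[Si](C)(C)C | intermediate
21 | 2-(trimethylsilyl)ethyl 2,3,8-tribromo-6-oxo-7-[(R)-1-(tert-butyldiphenylsilyloxy)butyl]-5-oxaspiro[3.4]oct-7-ene-1-carboxylate | BrC1=C([C@@H](CCC)O[Si](c3ccccc3)(c3ccccc3)C(C)(C)C)C(=O)O[C@@]12[C@@H](Br)[C@H](Br)[C@H]2C(=O)OCC[Si](C)(C)C | intermediate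
22 | 2,3,8-tribromo-6-oxo-7-[(R)-1-(tert-butyldiphenylsilyloxy)butyl]-5-oxaspiro[3.4]oct-7-ene-1-carboxylic acid | BrC1=C([C@@H](CCC)O[Si](c3ccccc3)(c3ccccc3)C(C)(C)C)C(=O)O[C@@]12[C@@H](Br)[C@H](Br)[C@H]2C(=O)O | intermediate
23 | acid chloride of 22 | BrC1=C([C@@H](CCC)O[Si](c3ccccc3)(c3ccccc3)C(C)(C)C)C(=O)O[C@@]12[C@@H](Br)[C@H](Br)[C@H]2C(=O)Cl | intermediate
24 | ketene from 23 (oxomethylidene group on the cyclobutane carbon next to the spiro centre) | BrC1=C([C@@H](CCC)O[Si](c3ccccc3)(c3ccccc3)C(C)(C)C)C(=O)O[C@@]12[C@@H](Br)[C@H](Br)C2=C=O | intermediate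
25 | dispiro cycloadduct: 4-bromobutenolide and 3-(triisopropylsilyloxy)cyclobut-2-enone spiro-fused to adjacent carbons of the trans-dibromocyclobutane (expected epimer: ketone carbon anti, enol-ether carbon syn to the adjacent C–Br) | BrC1=C([C@@H](CCC)O[Si](c3ccccc3)(c3ccccc3)C(C)(C)C)C(=O)O[C@@]12[C@@H](Br)[C@H](Br)[C@@]24C(=O)C([C@H](CCC)O[Si](c3ccccc3)(c3ccccc3)C(C)(C)C)=C4O[Si](C(C)C)(C(C)C)C(C)C | intermediate
26 | dispiro 1,3-dione from 25 (drawn as the diketone; new spiro carbon not fixed) | BrC1=C([C@@H](CCC)O[Si](c3ccccc3)(c3ccccc3)C(C)(C)C)C(=O)O[C@@]12[C@@H](Br)[C@H](Br)C24C(=O)C([C@H](CCC)O[Si](c3ccccc3)(c3ccccc3)C(C)(C)C)C4=O | intermediate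
27 | bis-spiro 4-bromobutenolide / tetronic acid (both lactone oxygens trans to their adjacent C–Br) | BrC1=C([C@@H](CCC)O[Si](c3ccccc3)(c3ccccc3)C(C)(C)C)C(=O)O[C@@]12[C@@H](Br)[C@H](Br)[C@@]24OC(=O)C([C@H](CCC)O[Si](c3ccccc3)(c3ccccc3)C(C)(C)C)=C4O | intermediate
28 | bis(4-bromobutenolide) bis(tert-butyldiphenylsilyl ether) | BrC1=C([C@@H](CCC)O[Si](c3ccccc3)(c3ccccc3)C(C)(C)C)C(=O)O[C@@]12[C@@H](Br)[C@H](Br)[C@@]24OC(=O)C([C@H](CCC)O[Si](c3ccccc3)(c3ccccc3)C(C)(C)C)=C4Br | intermediate
29 | bis(4-bromobutenolide) diol, one (R)- and one (S)-1-hydroxybutyl group | BrC1=C([C@@H](CCC)O)C(=O)O[C@@]12[C@@H](Br)[C@H](Br)[C@@]24OC(=O)C([C@H](CCC)O)=C4Br | intermediate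
30 | CNP0266230.1 (bis-spiro trans-dibromocyclobutane bis(4-bromobutenolide) diacetate) | CCC[C@H](OC(C)=O)C1=C(Br)[C@@]2(OC1=O)[C@@H](Br)[C@H](Br)[C@@]21OC(=O)C([C@@H](CCC)OC(C)=O)=C1Br | target

**Step count and risks**

Total step count: 19. Longest linear sequence: 12 steps (steps 8 to 19 from anhydride 11; the branch from 1 through steps 2, 5, 7 and 11 to 19 is equally long).

Steps most likely to fail:

1. Step 15 (and, on an easier substrate, step 11). The ketene terminus is flanked on both faces, so the cycloaddition may be slow enough for ketene oligomerisation or base-induced loss of HBr or of the lactone carboxylate to take over. Fallback by the keteniminium route, setting out from 22 and coming back at 26: acid chloride 23 is treated with N,N-dimethyltrimethylsilylamine at −78 °C to give the N,N-dimethylamide F1. Triflic anhydride and 2,6-di-tert-butylpyridine convert it without free amine into the more electrophilic keteniminium triflate F2, which adds siloxyalkyne 8 to give the cyclobuteniminium triflate F3. Aqueous HCl hydrolyses F3 to dione 26.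

2. Step 16 (and step 12). Oxidation of the electron-rich enol carbon may outrun oxygen insertion, and discrimination between the two carbonyls may be poor. Fallback setting out from 26 and coming back at 27: N-bromosuccinimide brominates the enol carbon to give the non-enolisable 2-bromo-1,3-dione F4. A peracid (m-chloroperbenzoic acid, NaHCO3) then effects the Baeyer–Villiger insertion at the less hindered carbonyl to give the 3-bromofuran-2,4-dione F5. Aqueous Na2S2O3 removes the positive bromine and returns tetronic acid 27.

3. Step 8. Enantioselection may be poor with an alcohol other than methanol, which would erode the optical purity of the whole ring system. Fallback by classical resolution, setting out from 11 and 12 and coming back at 14: opening catalysed by 4-(dimethylamino)pyridine gives 13 together with its enantiomer, ent-13 F6. Epimerisation as in step 9 gives 14 together with ent-14 F7. Crystallisation with 1-phenylethylamine gives the 1-phenylethanaminium salt F8 of 14 (one enantiomer of the amine is used, chosen so that this salt is the less soluble one), and acidification returns 14.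

Further compounds
F1 | step 15 | N,N-dimethylamide of acid 22 | BrC1=C([C@@H](CCC)O[Si](c3ccccc3)(c3ccccc3)C(C)(C)C)C(=O)O[C@@]12[C@@H](Br)[C@H](Br)[C@H]2C(=O)N(C)C
F2 | step 15 | keteniminium triflate from F1 | BrC1=C([C@@H](CCC)O[Si](c3ccccc3)(c3ccccc3)C(C)(C)C)C(=O)O[C@@]12[C@@H](Br)[C@H](Br)C2=C=[N+](C)C.[O-]S(=O)(=O)C(F)(F)F
F3 | step 15 | 3-(triisopropylsilyloxy)cyclobuteniminium triflate cycloadduct | BrC1=C([C@@H](CCC)O[Si](c3ccccc3)(c3ccccc3)C(C)(C)C)C(=O)O[C@@]12[C@@H](Br)[C@H](Br)[C@@]24C(=[N+](C)C)C([C@H](CCC)O[Si](c3ccccc3)(c3ccccc3)C(C)(C)C)=C4O[Si](C(C)C)(C(C)C)C(C)C.[O-]S(=O)(=O)C(F)(F)F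
F4 | step 16 | 2-bromo-1,3-dione from 26 | BrC1=C([C@@H](CCC)O[Si](c3ccccc3)(c3ccccc3)C(C)(C)C)C(=O)O[C@@]12[C@@H](Br)[C@H](Br)C24C(=O)C(Br)([C@H](CCC)O[Si](c3ccccc3)(c3ccccc3)C(C)(C)C)C4=O
F5 | step 16 | 3-bromofuran-2,4-dione (bromolactone) from F4 | BrC1=C([C@@H](CCC)O[Si](c3ccccc3)(c3ccccc3)C(C)(C)C)C(=O)O[C@@]12[C@@H](Br)[C@H](Br)[C@@]24OC(=O)C(Br)([C@H](CCC)O[Si](c3ccccc3)(c3ccccc3)C(C)(C)C)C4=O
F6 | step 8 | ent-13, (1S,2R)-2-{[2-(trimethylsilyl)ethoxy]carbonyl}cyclobut-3-ene-1-carboxylic acid | OC(=O)[C@H]1C=C[C@H]1C(=O)OCC[Si](C)(C)C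
F7 | step 8 | ent-14, (1S,2S)-2-{[2-(trimethylsilyl)ethoxy]carbonyl}cyclobut-3-ene-1-carboxylic acid | OC(=O)[C@H]1C=C[C@@H]1C(=O)OCC[Si](C)(C)C
F8 | step 8 | 1-phenylethanaminium salt of 14 (the structure does not show the hand of the amine) | [O-]C(=O)[C@@H]1C=C[C@H]1C(=O)OCC[Si](C)(C)C.CC([NH3+])c1ccccc1
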